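**Retrosynthetic overview**

- Target 9 comes from the 2-silyl isoflavone 7 by protodesilylation at C2 and hydrogenolysis of the two benzyl ethers.
- The strategy rests on the O1–C2=C3–C4 unit of ring C. Ring C is cut at O1–C2 and C3–C4, so that C2=C3 is the alkyne of 6 set between the phenol oxygen (O1) and the formyl carbon (C4) of the ring A salicylaldehyde 2. Ring B sits on the alkyne carbon that becomes C3, and SiMe3 on the other carbon stands in for the C2 hydrogen.
- Aldehyde 2 comes from 2,4,6-trihydroxybenzaldehyde 1 by twofold O-benzylation. Alkyne 6 comes from iodide 4 and ethynyltrimethylsilane 5 by Sonogashira coupling, and 4 from 1,2,3,5-tetramethoxybenzene 3 by iodination.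
- Ring order: rings A and B are bought; ring C is the only ring made (step 4).

Key step: step 4

Assumption: the target has no stereocentre, so no stereocontrol is needed; 1, 3 and 5 are taken as purchased.

**Route**

Step 1
Reactants: 1 2,4,6-trihydroxybenzaldehyde
Product: 2 2,4-bis(benzyloxy)-6-hydroxybenzaldehyde
Conditions: BnBr (2.1 equiv), K2CO3 (2.2 equiv), DMF, 0 °C to rt
Reagents that add atoms: benzyl bromide, BrCc1ccccc1
Why: Williamson etherification in which the 4-OH and one ortho OH are alkylated, while the remaining ortho OH is held in a hydrogen bond to the formyl oxygen and should resist a third alkylation with two equivalents of halide at room temperature.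

Step 2
Reactants: 3 1,2,3,5-tetramethoxybenzene
Product: 4 2-iodo-1,3,4,5-tetramethoxybenzene
Conditions: NIS (1.0 equiv), CF3CO2H (cat.), MeCN, 0 °C to rt, dark
Reagents that add atoms: N-iodosuccinimide, O=C1CCC(=O)N1I
Why: Electrophilic aromatic iodination, in which the two open ring positions of 3 are equivalent by symmetry and strongly activated by the methoxy groups, so one mono-iodide should form.

Step 3
Reactants: 4 2-iodo-1,3,4,5-tetramethoxybenzene; 5 ethynyltrimethylsilane
Product: 6 trimethyl[(2,3,4,6-tetramethoxyphenyl)ethynyl]silane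
Conditions: PdCl2(PPh3)2 (5 mol %), CuI (10 mol %), Et3N/THF, 60 °C
Reagents that add atoms: none
Why: Sonogashira coupling of an aryl iodide with a terminal alkyne, heated gently because the iodide is electron-rich and flanked by two methoxy groups, with the silyl group blocking the second alkyne terminus.

Step 4
Reactants: 2 2,4-bis(benzyloxy)-6-hydroxybenzaldehyde; 6 trimethyl[(2,3,4,6-tetramethoxyphenyl)ethynyl]silane
Product: 7 5,7-bis(benzyloxy)-3-(2,3,4,6-tetramethoxyphenyl)-2-(trimethylsilyl)chromen-4-one
Conditions: [RhCl2(C5Me5)]2 (5 mol %), Cu(OAc)2 (2.2 equiv, anhydrous), o-xylene, 120 °C, N2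
Reagents that add atoms: none
Why: This is the rhodium-catalysed oxidative [4+2] annulation of salicylaldehydes with internal alkynes, a known chromone synthesis, here run with a silyl aryl alkyne of the kind used in related trivalent-rhodium annulations. The phenoxide of 2 binds trivalent rhodium and directs cleavage of the formyl C–H bond to a five-membered acyl rhodacycle; 6 inserts into the Rh–acyl bond (C3–C4 formed) to give a seven-membered oxarhodacycle, and C–O reductive elimination (O1–C2 formed) releases 7 while Cu(OAc)2 returns monovalent rhodium to the trivalent state. Ring C, the six-membered pyranone, is thus closed by reductive elimination between the phenol oxygen and the rhodium-bound vinyl carbon, the alkyne supplying C2 and C3. No stereocentre is formed. The step needs one regiochemistry of insertion, silyl-bearing carbon on rhodium (future C2) and aryl-bearing carbon on the acyl carbon (future C3), which the α-silyl stabilisation of the C–Rh bond and the preference of the large SiMe3 group for the longer C–Rh bond should secure. Anhydrous Cu(OAc)2 is used so that the C–Si bond is not cleaved before the annulation.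

Step 5
Reactants: 7 5,7-bis(benzyloxy)-3-(2,3,4,6-tetramethoxyphenyl)-2-(trimethylsilyl)chromen-4-one
Product: 8 5,7-bis(benzyloxy)-3-(2,3,4,6-tetramethoxyphenyl)chromen-4-one
Conditions: Bu4NF (1.5 equiv), AcOH (1.5 equiv), THF, 0 °C to rt
Reagents that add atoms: none
Why: Fluoride-induced protodesilylation of a vinylsilane whose silicon-bearing sp2 carbon is α to the ring oxygen, with acetic acid as proton source and buffer so that the medium stays too weakly basic to open the pyranone.

Step 6
Reactants: 8 5,7-bis(benzyloxy)-3-(2,3,4,6-tetramethoxyphenyl)chromen-4-one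
Product: 9 5,7-dihydroxy-3-(2,3,4,6-tetramethoxyphenyl)chromen-4-one
Conditions: H2 (1 atm), 10% Pd/C, EtOAc/MeOH, rt
Reagents that add atoms: none
Why: Catalytic hydrogenolysis of benzyl aryl ethers, under which the methyl ethers and the hindered, vinylogous-ester C2=C3 bond of the isoflavone should stay untouched at one atmosphere and room temperature.

**Compound list**

1 | 2,4,6-trihydroxybenzaldehyde | O=Cc1c(O)cc(O)cc1O | starting material
2 | 2,4-bis(benzyloxy)-6-hydroxybenzaldehyde | O=Cc1c(O)cc(OCc2ccccc2)cc1OCc1ccccc1 | intermediate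
3 | 1,2,3,5-tetramethoxybenzene | COc1cc(OC)c(OC)c(OC)c1 | starting material
4 | 2-iodo-1,3,4,5-tetramethoxybenzene | COc1cc(OC)c(I)c(OC)c1OC | intermediate
5 | ethynyltrimethylsilane | C#C[Si](C)(C)C | starting material
6 | trimethyl[(2,3,4,6-tetramethoxyphenyl)ethynyl]silane | COc1cc(OC)c(C#C[Si](C)(C)C)c(OC)c1OC | intermediate
7 | 5,7-bis(benzyloxy)-3-(2,3,4,6-tetramethoxyphenyl)-2-(trimethylsilyl)chromen-4-one | COc1cc(OC)c(-c2c([Si](C)(C)C)oc3cc(OCc4ccccc4)cc(OCc4ccccc4)c3c2=O)c(OC)c1OC | intermediate
8 | 5,7-bis(benzyloxy)-3-(2,3,4,6-tetramethoxyphenyl)chromen-4-one | COc1cc(OC)c(-c2coc3cc(OCc4ccccc4)cc(OCc4ccccc4)c3c2=O)c(OC)c1OC | intermediate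
9 | 5,7-dihydroxy-3-(2,3,4,6-tetramethoxyphenyl)chromen-4-one | COc1cc(OC)c(-c2coc3cc(O)cc(O)c3c2=O)c(OC)c1OC | target

**Step count**

Total steps: 6. Longest linear sequence: 5 steps (3 → 4 → 6 → 7 → 8 → 9).

**Steps most likely to fail**

1. Step 4. The insertion may be slow or go in the wrong orientation, because the aryl end of the alkyne, with two ortho methoxy groups, is about as bulky as the silyl end. The C–Si bond may also be cleaved early, or the acyl rhodium may lose CO. The fallback is a Suzuki route to the same isoflavone; it sets out from 2 and 4 and comes back at 8.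
 - Aldehyde 2 is treated with MeMgBr (excess, THF, 0 °C) to give racemic 1-[2,4-bis(benzyloxy)-6-hydroxyphenyl]ethanol F1.
 - Oxidation with MnO2 in CH2Cl2 gives 1-[2,4-bis(benzyloxy)-6-hydroxyphenyl]ethanone F2.
 - Condensation with N,N-dimethylformamide dimethyl acetal (toluene, 90 °C) gives (E)-1-[2,4-bis(benzyloxy)-6-hydroxyphenyl]-3-(dimethylamino)prop-2-en-1-one F3.
 - Iodine in CHCl3 at rt closes the ring with loss of dimethylamine to 5,7-bis(benzyloxy)-3-iodochromen-4-one F4.
 - Separately, iodide 4 is converted by iodine–lithium exchange (n-BuLi, THF, −78 °C), B(OiPr)3 and mild acidic hydrolysis into (2,3,4,6-tetramethoxyphenyl)boronic acid F5.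
 - Suzuki coupling of F4 with F5 (Pd(OAc)2, SPhos, K3PO4, toluene/H2O, 80 °C) gives 8, which goes on through step 6.

2. Step 5. The pyranone may be opened by base derived from the fluoride source faster than silicon is removed, or the C–Si cleavage may stall under the buffered conditions. The fallback uses the ring opening on purpose; it sets out from 7 and comes back at 8.
 - Hot aqueous ethanolic KOH opens the pyranone, cleaves the C–Si bond and removes C2 as formate, the classical alkaline degradation of an isoflavone, to give 1-[2,4-bis(benzyloxy)-6-hydroxyphenyl]-2-(2,3,4,6-tetramethoxyphenyl)ethanone F6.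
 - Deoxybenzoin F6 is reclosed with N,N-dimethylformamide dimethyl acetal (DMF, 100 °C, then dilute acid), which puts back C2 as a CH and gives 8.

3. Step 1. Benzylation may not stop cleanly at the diether: the third hydroxyl may be alkylated, the electron-rich ring may be C-benzylated, or mono-ether may remain. The fallback over-protects and then unmasks one position; it sets out from 1 and comes back at 2.
 - Exhaustive benzylation (BnBr in excess, K2CO3, DMF, 60 °C) gives 2,4,6-tris(benzyloxy)benzaldehyde F7.
 - MgBr2·OEt2 (toluene/Et2O, reflux) removes one benzyl group ortho to the formyl group through the magnesium chelate of the aldehyde and the ortho ether oxygen, giving 2.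

**Further compounds**

F1 | step 4 | 1-[2,4-bis(benzyloxy)-6-hydroxyphenyl]ethanol (racemic) | CC(O)c1c(O)cc(OCc2ccccc2)cc1OCc1ccccc1
F2 | step 4 | 1-[2,4-bis(benzyloxy)-6-hydroxyphenyl]ethanone | CC(=O)c1c(O)cc(OCc2ccccc2)cc1OCc1ccccc1
F3 | step 4 | (E)-1-[2,4-bis(benzyloxy)-6-hydroxyphenyl]-3-(dimethylamino)prop-2-en-1-one | CN(C)/C=C/C(=O)c1c(O)cc(OCc2ccccc2)cc1OCc1ccccc1
F4 | step 4 | 5,7-bis(benzyloxy)-3-iodochromen-4-one | O=c1c(I)coc2cc(OCc3ccccc3)cc(OCc3ccccc3)c12
F5 | step 4 | (2,3,4,6-tetramethoxyphenyl)boronic acid | COc1cc(OC)c(B(O)O)c(OC)c1OC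
F6 | step 5 | 1-[2,4-bis(benzyloxy)-6-hydroxyphenyl]-2-(2,3,4,6-tetramethoxyphenyl)ethanone | COc1cc(OC)c(CC(=O)c2c(O)cc(OCc3ccccc3)cc2OCc2ccccc2)c(OC)c1OC
F7 | step 1 | 2,4,6-tris(benzyloxy)benzaldehyde | O=Cc1c(OCc2ccccc2)cc(OCc2ccccc2)cc1OCc1ccccc1
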